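The route rests on cutting the bond between the guaiacyl ring carbon C1' and C2 of the 1,4-dioxane ring. C2 is at once an acetal-level carbon on O1 (the catechol oxygen para to the side chain) and benzylic to a 4-oxygenated arene, so it can be a masked aldehyde first and a quinone-methide-like cation afterwards. In one flask, an aryl Grignard adds to the ring-opened form of a (3R)-3-(silyloxymethyl)-6-bromo-1,4-benzodioxan-2-ol (lactol), and acid then recloses O1–C2 through the benzylic cation, as the biosynthesis does, setting C2 trans to C3 whatever the carbinol configuration. The lactol comes from methyl (S)-glycerate and 4-bromo-2-hydroxybenzaldehyde.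

Key step: step 6

Assumption: methyl (S)-glycerate (3) is treated as purchasable; otherwise it is one acidic methanolysis away from commercial methyl (S)-2,2-dimethyl-1,3-dioxolane-4-carboxylate.

Step 1
Reactants: 1 4-bromo-2-methoxyphenol
Product: 2 (4-bromo-2-methoxyphenoxy)(tert-butyl)dimethylsilane
Conditions: TBSCl, imidazole, DMF, rt
Reagents that add atoms: tert-butyldimethylsilyl chloride (TBSCl), CC(C)(C)[Si](C)(C)Cl
Why: Imidazole-mediated O-silylation of the phenol masks the acidic OH so that the aryl bromide can later be converted into a Grignard reagent.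

Step 2
Reactants: 3 methyl (2S)-2,3-dihydroxypropanoate
Product: 4 methyl (2S)-3-[(tert-butyldiphenylsilyl)oxy]-2-hydroxypropanoate
Conditions: TBDPSCl (1.05 equiv), imidazole, CH2Cl2, 0 °C
Reagents that add atoms: tert-butyldiphenylsilyl chloride (TBDPSCl), CC(C)(C)[Si](Cl)(c1ccccc1)c1ccccc1
Why: Silyl ether formation with the bulky TBDPSCl should be selective for the primary OH over the secondary α-hydroxy-ester OH, and it leaves the stereocentre untouched.

Step 3
Reactants: 4 methyl (2S)-3-[(tert-butyldiphenylsilyl)oxy]-2-hydroxypropanoate; 5 4-bromo-2-hydroxybenzaldehyde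
Product: 6 methyl (2R)-2-(5-bromo-2-formylphenoxy)-3-[(tert-butyldiphenylsilyl)oxy]propanoate
Conditions: PPh3, DIAD, toluene, 0 °C → rt
Reagents that add atoms: none
Why: Mitsunobu etherification of an α-hydroxy ester with an acidic phenol proceeds by SN2 at the carbinol carbon, so the (S) centre is inverted to the (R) aryl ether that becomes C3 of the target.

Step 4
Reactants: 6 methyl (2R)-2-(5-bromo-2-formylphenoxy)-3-[(tert-butyldiphenylsilyl)oxy]propanoate
Product: 8 methyl (2R)-2-(5-bromo-2-hydroxyphenoxy)-3-[(tert-butyldiphenylsilyl)oxy]propanoate, via aryl formate 7 (not isolated)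
Conditions: mCPBA, NaHCO3, CH2Cl2, rt; then Et3N (cat.), MeOH, 0 °C
Reagents that add atoms: meta-chloroperoxybenzoic acid (mCPBA), OOC(=O)c1cccc(Cl)c1
Why: Baeyer–Villiger (Dakin-type) oxidation of an ortho-alkoxybenzaldehyde migrates the aryl group to give the aryl formate, and mild methanolysis then frees the phenol that becomes O1, para to bromine.

Step 5
Reactants: 8 methyl (2R)-2-(5-bromo-2-hydroxyphenoxy)-3-[(tert-butyldiphenylsilyl)oxy]propanoate
Product: 9 (2RS,3R)-6-bromo-3-{[(tert-butyldiphenylsilyl)oxy]methyl}-2,3-dihydro-1,4-benzodioxin-2-ol (lactol; both C2 anomers)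
Conditions: DIBAL-H (2.2 equiv), CH2Cl2, −78 °C; aq. Rochelle salt
Reagents that add atoms: none
Why: DIBAL-H partial reduction of the methyl ester should stop at the aluminium hemiacetal (one equivalent is spent on the phenol), and on work-up the aldehyde is trapped by the ortho-phenol as the six-membered lactol, which shields the α-stereocentre from enolization.

Step 6
Reactants: 9 (2RS,3R)-6-bromo-3-{[(tert-butyldiphenylsilyl)oxy]methyl}-2,3-dihydro-1,4-benzodioxin-2-ol; 2 (4-bromo-2-methoxyphenoxy)(tert-butyl)dimethylsilane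
Product: 13 (2R,3R)-6-bromo-2-[4-(tert-butyldimethylsilyloxy)-3-methoxyphenyl]-3-[(tert-butyldiphenylsilyloxy)methyl]-2,3-dihydro-1,4-benzodioxine (2,3-trans), via aryl Grignard 10 (not isolated), via ring-opened aldehyde 11 (not isolated), via benzylic diol 12 (not isolated)
Conditions: 2, Mg, THF (→ 10, 2.3 equiv); 9, THF, −78 → 0 °C; then MeSO3H (2.6 equiv), THF → CH2Cl2, 0 °C → rt
Reagents that add atoms: none
Why: The first equivalent of 10 deprotonates lactol 9, whose magnesium lactolate opens to phenoxide-aldehyde 11, and a second equivalent adds to the aldehyde carbon to forge the C1'–C2 bond and give diol 12 as a mixture of carbinol epimers; MeSO3H then ionizes the 4-silyloxy-3-methoxybenzylic alcohol to an O-silylated p-quinone-methide cation that the catechol OH para to bromine captures. The closest known reaction types are Grignard addition to a lactol and the acid-mediated cyclodehydration of arylglycerol β-(2-hydroxyaryl) ethers to 2-aryl-1,4-benzodioxanes, the laboratory counterpart of the quinone-methide ring closure of the biosynthesis. The dioxane ring closes by 6-exo-trig attack of O1 on the planar benzylic carbon C2. C2 is set by the resident C3 stereocentre: closure through a half-chair with the aryl group and CH2OSi both pseudo-equatorial gives the 2,3-trans isomer, and because the C2–O1 bond can re-ionize under the acid, both epimers of 12 and any cis product should converge on the more stable trans-(2R,3R) compound. The step needs addition to outrun enolization of the α-aryloxy aldehyde, which the low temperature and the lactol (it keeps the free aldehyde concentration low) should secure, and it needs O-capture to beat C-alkylation of arenes, which the intramolecular six-membered closure and a short acid exposure should secure.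

Step 7
Reactants: 13 (2R,3R)-6-bromo-2-[4-(tert-butyldimethylsilyloxy)-3-methoxyphenyl]-3-[(tert-butyldiphenylsilyloxy)methyl]-2,3-dihydro-1,4-benzodioxine
Product: 14 (E)-3-{(2R,3R)-2-[4-(tert-butyldimethylsilyloxy)-3-methoxyphenyl]-3-[(tert-butyldiphenylsilyloxy)methyl]-2,3-dihydro-1,4-benzodioxin-6-yl}prop-2-enoic acid
Conditions: acrylic acid, Pd(OAc)2 (5 mol%), P(o-tol)3 (10 mol%), Et3N, DMF, 90 °C
Reagents that add atoms: acrylic acid, C=CC(=O)O
Why: Mizoroki–Heck coupling of the aryl bromide with acrylic acid should give the (E)-cinnamic acid through syn-insertion and syn-β-hydride elimination, without touching the two stereocentres.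

Step 8
Reactants: 14 (E)-3-{(2R,3R)-2-[4-(tert-butyldimethylsilyloxy)-3-methoxyphenyl]-3-[(tert-butyldiphenylsilyloxy)methyl]-2,3-dihydro-1,4-benzodioxin-6-yl}prop-2-enoic acid
Product: 15 (E)-3-[(2R,3R)-2-(4-hydroxy-3-methoxyphenyl)-3-(hydroxymethyl)-2,3-dihydro-1,4-benzodioxin-6-yl]prop-2-enoic acid (target)
Conditions: TBAF, AcOH, THF, 0 °C → rt
Reagents that add atoms: none
Why: Fluoride-mediated desilylation should remove both the aryl TBS and the primary TBDPS ether, with AcOH buffering so that the liberated phenoxide does not open the C2–O1 bond through a quinone methide.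

Compound list
1 | 4-bromo-2-methoxyphenol | COc1cc(Br)ccc1O | starting material
2 | (4-bromo-2-methoxyphenoxy)(tert-butyl)dimethylsilane | COc1cc(Br)ccc1O[Si](C)(C)C(C)(C)C | intermediate
3 | methyl (2S)-2,3-dihydroxypropanoate (methyl (S)-glycerate) | COC(=O)[C@@H](O)CO | starting material
4 | methyl (2S)-3-[(tert-butyldiphenylsilyl)oxy]-2-hydroxypropanoate | COC(=O)[C@@H](O)CO[Si](c1ccccc1)(c1ccccc1)C(C)(C)C | intermediate
5 | 4-bromo-2-hydroxybenzaldehyde | O=Cc1ccc(Br)cc1O | starting material
6 | methyl (2R)-2-(5-bromo-2-formylphenoxy)-3-[(tert-butyldiphenylsilyl)oxy]propanoate | COC(=O)[C@H](Oc1cc(Br)ccc1C=O)CO[Si](c1ccccc1)(c1ccccc1)C(C)(C)C | intermediate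
7 | methyl (2R)-2-[5-bromo-2-(formyloxy)phenoxy]-3-[(tert-butyldiphenylsilyl)oxy]propanoate (aryl formate, not isolated) | COC(=O)[C@H](Oc1cc(Br)ccc1OC=O)CO[Si](c1ccccc1)(c1ccccc1)C(C)(C)C | intermediate
8 | methyl (2R)-2-(5-bromo-2-hydroxyphenoxy)-3-[(tert-butyldiphenylsilyl)oxy]propanoate | COC(=O)[C@H](Oc1cc(Br)ccc1O)CO[Si](c1ccccc1)(c1ccccc1)C(C)(C)C | intermediate
9 | (2RS,3R)-6-bromo-3-{[(tert-butyldiphenylsilyl)oxy]methyl}-2,3-dihydro-1,4-benzodioxin-2-ol (lactol, both C2 anomers) | OC1Oc2ccc(Br)cc2O[C@@H]1CO[Si](c1ccccc1)(c1ccccc1)C(C)(C)C | intermediate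
10 | [4-(tert-butyldimethylsilyloxy)-3-methoxyphenyl]magnesium bromide (not isolated) | COc1cc([Mg]Br)ccc1O[Si](C)(C)C(C)(C)C | intermediate
11 | (2R)-2-(5-bromo-2-hydroxyphenoxy)-3-[(tert-butyldiphenylsilyl)oxy]propanal (ring-opened form of 9, present as its magnesium phenoxide, not isolated) | O=C[C@H](Oc1cc(Br)ccc1O)CO[Si](c1ccccc1)(c1ccccc1)C(C)(C)C | intermediate
12 | (1RS,2R)-2-(5-bromo-2-hydroxyphenoxy)-3-[(tert-butyldiphenylsilyl)oxy]-1-[4-(tert-butyldimethylsilyloxy)-3-methoxyphenyl]propan-1-ol (both carbinol epimers, not isolated) | COc1cc(C(O)[C@H](Oc2cc(Br)ccc2O)CO[Si](c2ccccc2)(c2ccccc2)C(C)(C)C)ccc1O[Si](C)(C)C(C)(C)C | intermediate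
13 | (2R,3R)-6-bromo-2-[4-(tert-butyldimethylsilyloxy)-3-methoxyphenyl]-3-[(tert-butyldiphenylsilyloxy)methyl]-2,3-dihydro-1,4-benzodioxine (trans) | COc1cc([C@H]2Oc3ccc(Br)cc3O[C@@H]2CO[Si](c2ccccc2)(c2ccccc2)C(C)(C)C)ccc1O[Si](C)(C)C(C)(C)C | intermediate
14 | (E)-3-{(2R,3R)-2-[4-(tert-butyldimethylsilyloxy)-3-methoxyphenyl]-3-[(tert-butyldiphenylsilyloxy)methyl]-2,3-dihydro-1,4-benzodioxin-6-yl}prop-2-enoic acid | COc1cc([C@H]2Oc3ccc(/C=C/C(=O)O)cc3O[C@@H]2CO[Si](c2ccccc2)(c2ccccc2)C(C)(C)C)ccc1O[Si](C)(C)C(C)(C)C | intermediate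
15 | (E)-3-[(2R,3R)-2-(4-hydroxy-3-methoxyphenyl)-3-(hydroxymethyl)-2,3-dihydro-1,4-benzodioxin-6-yl]prop-2-enoic acid | COc1cc([C@H]2Oc3ccc(/C=C/C(=O)O)cc3O[C@@H]2CO)ccc1O | target

Total step count: 8. Longest linear sequence: 7 steps (steps 2–8, from 3 to 15).

Steps most likely to fail

Step 6 (key step). The Grignard base may deprotonate the α-C–H of the ring-opened aldehyde during the addition, eroding C3. In the acid stage the benzylic cation may lose the C3 proton to an enol ether, alkylate an arene (including the spent anisole-type arene) instead of being captured by O1, or fail to converge fully on the trans isomer. The fallback sets out from lactol 9 and never opens the ring to a free aldehyde. Acetylation (Ac2O, pyridine, DMAP) would give the anomeric acetate (3R)-6-bromo-3-{[(tert-butyldiphenylsilyl)oxy]methyl}-2,3-dihydro-1,4-benzodioxin-2-yl acetate F1. Commercial 2-methoxy-4-(4,4,5,5-tetramethyl-1,3,2-dioxaborolan-2-yl)phenol and KHF2 would give potassium (4-hydroxy-3-methoxyphenyl)trifluoroborate F2. BF3·OEt2 in MeCN/CH2Cl2 at 0 °C should ionize F1 to the cyclic C2 oxocarbenium ion, which takes up the aryl group of F2 (C-glycosylation-type substitution of an O,O-acetal by an organotrifluoroborate, aryl entering trans to the C3 substituent). This would give 4-[(2R,3R)-6-bromo-3-{[(tert-butyldiphenylsilyl)oxy]methyl}-2,3-dihydro-1,4-benzodioxin-2-yl]-2-methoxyphenol F3, and TBSCl/imidazole then returns to 13.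

Step 5. Reduction may run past the aldehyde oxidation level to the primary alcohol, or the aluminium hemiacetal may collapse before the quench. The fallback sets out from 8 and accepts full reduction. LiBH4 (THF, 0 °C) would give 4-bromo-2-{[(2S)-1-[(tert-butyldiphenylsilyl)oxy]-3-hydroxypropan-2-yl]oxy}phenol F4 (same spatial arrangement; the descriptor changes only through priorities). Parikh–Doering oxidation (SO3·pyridine, DMSO, iPr2NEt, CH2Cl2, 0 °C) of the primary alcohol would give the aldehyde, which closes onto the phenol and comes back to the route at lactol 9.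

Step 3. The redox condensation at the hindered secondary carbinol may be slow, with competing elimination to the silyloxy-acrylate or partial loss of configurational purity. The fallback sets out from 4 and replaces it with a sulfonate displacement. Tf2O/2,6-lutidine (CH2Cl2, −78 °C) would give methyl (2S)-3-[(tert-butyldiphenylsilyl)oxy]-2-{[(trifluoromethyl)sulfonyl]oxy}propanoate F5. SN2 displacement by the potassium phenoxide of 5 (K2CO3, MeCN, −20 → 0 °C) should proceed with the same inversion and comes back to the route at 6.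

Further compounds
F1 | step 6 | (3R)-6-bromo-3-{[(tert-butyldiphenylsilyl)oxy]methyl}-2,3-dihydro-1,4-benzodioxin-2-yl acetate | CC(=O)OC1Oc2ccc(Br)cc2O[C@@H]1CO[Si](c1ccccc1)(c1ccccc1)C(C)(C)C
F2 | step 6 | potassium (4-hydroxy-3-methoxyphenyl)trifluoroborate | COc1cc([B-](F)(F)F)ccc1O.[K+]
F3 | step 6 | 4-[(2R,3R)-6-bromo-3-{[(tert-butyldiphenylsilyl)oxy]methyl}-2,3-dihydro-1,4-benzodioxin-2-yl]-2-methoxyphenol | COc1cc([C@H]2Oc3ccc(Br)cc3O[C@@H]2CO[Si](c2ccccc2)(c2ccccc2)C(C)(C)C)ccc1O
F4 | step 5 | 4-bromo-2-{[(2S)-1-[(tert-butyldiphenylsilyl)oxy]-3-hydroxypropan-2-yl]oxy}phenol | OC[C@H](Oc1cc(Br)ccc1O)CO[Si](c1ccccc1)(c1ccccc1)C(C)(C)C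
F5 | step 3 | methyl (2S)-3-[(tert-butyldiphenylsilyl)oxy]-2-{[(trifluoromethyl)sulfonyl]oxy}propanoate | COC(=O)[C@@H](OS(=O)(=O)C(F)(F)F)CO[Si](c1ccccc1)(c1ccccc1)C(C)(C)C
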